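## Retrosynthetic overview

- The target's only ring is a cyclohexene. Numbering: C1 = quaternary carbinol bearing C7H2OBz, C2 and C3 = acetoxy carbons, C4=C5 = alkene, C6 = free carbinol. C2–C1–C6 is an oxidised acetone unit whose C2 and C6 oxygens lie on the same ring face, so this 1,3-cis pair can be the two ring oxygens of a 1,3-dioxan-5-one with C1 as its carbonyl.
- Late disconnections: C6–OH from the enone (Luche reduction); C3–OAc from the epimeric carbinol (Mitsunobu inversion on the opened ring); C7–OBz and C1–C7 from a spiro-epoxide, made from the bridging ketone and a sulfur ylide.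
- Key disconnection C5–C6: palladium-catalysed alkenylation of the dioxanone enolate carbon C6 by the Z-iodoalkene carbon C5, closing the carbocycle as a C3–C4=C5 bridge across the dioxanone.
- C2–C3 comes from an (R)-proline anti aldol of 2,2-dimethyl-1,3-dioxan-5-one with 3-(trimethylsilyl)propynal; the C5–I bond is made from the alkyne.
- Ring order: the dioxanone ring is bought, the carbocycle is closed onto it in step 5, and the dioxane ring is opened again in step 8.

Key step: step 5

Remark: the atom numbers C1–C7 are used for every compound. C7 is installed while C3 still carries its equatorial silyloxy group, and C3 is inverted only after the dioxane ring is opened. In the bicycle an inverted C3 substituent would be axial on the same face as C7, so either order of installing them there would force one group in syn-axial to the other.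

## Route

Step 1
Reactants: 1 2,2-dimethyl-1,3-dioxan-5-one; 2 3-(trimethylsilyl)prop-2-ynal
Product: 3 (4R)-4-[(1R)-1-hydroxy-3-(trimethylsilyl)prop-2-yn-1-yl]-2,2-dimethyl-1,3-dioxan-5-one
Conditions: (R)-proline (30 mol%), DMF, 4 °C
Reagents that add atoms: none
Why: Proline enamine aldol reaction: the E-enamine of the cyclic ketone adds to the aldehyde through the hydrogen-bonded chair-like transition state, which should give the anti aldol and, with (R)-proline, the 4R,1'R pair (C2 as in the target, C3 as the epimer inverted in step 12).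

Step 2
Reactants: 3 (4R)-4-[(1R)-1-hydroxy-3-(trimethylsilyl)prop-2-yn-1-yl]-2,2-dimethyl-1,3-dioxan-5-one
Product: 4 (4R)-4-[(1R)-1-(tert-butyldimethylsilyloxy)-3-(trimethylsilyl)prop-2-yn-1-yl]-2,2-dimethyl-1,3-dioxan-5-one
Conditions: TBSOTf, 2,6-lutidine, CH2Cl2, −78 °C
Reagents that add atoms: tert-butyldimethylsilyl triflate, CC(C)(C)[Si](C)(C)OS(=O)(=O)C(F)(F)F
Why: O-Silylation with a silyl triflate and a hindered pyridine is fast at low temperature, so it should outrun retro-aldol cleavage or elimination of the β-hydroxy ketone, and the ether then blocks both.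

Step 3
Reactants: 4 (4R)-4-[(1R)-1-(tert-butyldimethylsilyloxy)-3-(trimethylsilyl)prop-2-yn-1-yl]-2,2-dimethyl-1,3-dioxan-5-one
Product: 5 (4R)-4-[(1R)-1-(tert-butyldimethylsilyloxy)-3-iodoprop-2-yn-1-yl]-2,2-dimethyl-1,3-dioxan-5-one
Conditions: N-iodosuccinimide, AgNO3 (10 mol%), acetone, 25 °C, dark
Reagents that add atoms: N-iodosuccinimide, O=C1CCC(=O)N1I
Why: Silver-catalysed iododesilylation is a known direct conversion of silylalkynes into 1-iodoalkynes under neutral conditions that should leave the ketone, the ketal and the silyl ether untouched.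

Step 4
Reactants: 5 (4R)-4-[(1R)-1-(tert-butyldimethylsilyloxy)-3-iodoprop-2-yn-1-yl]-2,2-dimethyl-1,3-dioxan-5-one
Product: 6 (4R)-4-[(1R,2Z)-1-(tert-butyldimethylsilyloxy)-3-iodoprop-2-en-1-yl]-2,2-dimethyl-1,3-dioxan-5-one
Conditions: 2-nitrobenzenesulfonylhydrazide, Et3N, THF–iPrOH, 25 °C
Reagents that add atoms: none
Why: Diimide reduction transfers two hydrogens in a concerted syn fashion to the iodoalkyne, giving the Z-iodoalkene without touching the C–I bond or the ketone (a hydroboration route would reduce the ketone).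

Step 5
Reactants: 6 (4R)-4-[(1R,2Z)-1-(tert-butyldimethylsilyloxy)-3-iodoprop-2-en-1-yl]-2,2-dimethyl-1,3-dioxan-5-one
Product: 8 (1R,5S,8R)-8-(tert-butyldimethylsilyloxy)-3,3-dimethyl-2,4-dioxabicyclo[3.3.1]non-6-en-9-one, via potassium enolate 7 (not isolated)
Conditions: Pd(PPh3)4 (10 mol%), KOPh (2 equiv), THF, 65 °C
Reagents that add atoms: none
Why: Zerovalent palladium inserts into the C5–I bond with retention of the Z geometry, phenoxide reversibly forms the potassium enolate 7 on the CH2 side, the enolate carbon C6 replaces iodide on divalent palladium, and reductive elimination forms C5–C6. The closest known reaction type is the Pd(PPh3)4-catalysed intramolecular α-alkenylation of ketone enolates by tethered vinyl iodides, established for bridged bicyclo[3.3.1]nonenones and their 2-aza analogues; the dioxanone is a new substrate for it, not a new reaction. The six-membered carbocycle C1–C6 closes in a 6-(enolendo) mode through a seven-membered palladacycle, as a C3–C4=C5 bridge between C2 and C6 of the dioxanone, whose side chain must sit axial. The new stereocentre C6 is fixed by the tether: anchored at C2, the vinyl group reaches only the enolate face that puts C6–O cis to C2–O (5S in the bicycle). The step needs enolisation at C6 and not at C2, which would open β-elimination of the silyloxy group or epimerisation; the weak, reversible base, the easier access to the CH2 group and the fact that only the C6 enolate leads on to product should secure this. Once the ring is closed both α-carbons are bridgeheads, so the β-silyloxy ketone 8 can no longer enolise, eliminate or undergo retro-aldol cleavage.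

Step 6
Reactants: 8 (1R,5S,8R)-8-(tert-butyldimethylsilyloxy)-3,3-dimethyl-2,4-dioxabicyclo[3.3.1]non-6-en-9-one; 9 trimethylsulfoxonium iodide
Product: 11 (1R,5S,8R,9S)-8-(tert-butyldimethylsilyloxy)-3,3-dimethylspiro[2,4-dioxabicyclo[3.3.1]non-6-ene-9,2'-oxirane] (epoxide oxygen on the dioxane side, CH2 on the side of the C6=C7–C8 bridge), via sulfoxonium betaine 10 (not isolated)
Conditions: NaH, DMSO, 25 °C; then 8 in THF, 25 to 50 °C
Reagents that add atoms: none
Why: Corey–Chaykovsky epoxidation of a non-enolisable ketone activated by two α-oxygens: the ylide carbon should enter from the side of the C3–C4=C5 bridge, where only the axial hydrogen on C3 stands in the way, because the gem-dimethyl ketal cannot keep a chair in the bicycle (its inner methyl would point into C4) and the flattened dioxane ring holds one methyl over the other face of the carbonyl; C7 thus ends up on the carbocycle side and the oxygen cis to the C2 and C6 oxygens, as C1 of the target requires.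

Step 7
Reactants: 11 (1R,5S,8R,9S)-8-(tert-butyldimethylsilyloxy)-3,3-dimethylspiro[2,4-dioxabicyclo[3.3.1]non-6-ene-9,2'-oxirane]; 12 benzoic acid
Product: 13 [(1R,5S,8R,9S)-8-(tert-butyldimethylsilyloxy)-9-hydroxy-3,3-dimethyl-2,4-dioxabicyclo[3.3.1]non-6-en-9-yl]methyl benzoate
Conditions: CsO2CPh (0.3 equiv), DMF, 80 °C
Reagents that add atoms: none
Why: Nucleophilic epoxide opening: benzoate attacks the only carbon open to SN2 displacement, the primary C7, from above the carbocycle (the equatorial silyloxy group on C3 is out of the way), and the tertiary alkoxide is protonated by benzoic acid, which regenerates the caesium benzoate.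

Step 8
Reactants: 13 [(1R,5S,8R,9S)-8-(tert-butyldimethylsilyloxy)-9-hydroxy-3,3-dimethyl-2,4-dioxabicyclo[3.3.1]non-6-en-9-yl]methyl benzoate
Product: 14 (1S,2R,3R,6S)-1-(benzoyloxymethyl)-3-(tert-butyldimethylsilyloxy)cyclohex-4-ene-1,2,6-triol
Conditions: AcOH–H2O (4:1), 25 °C
Reagents that add atoms: none
Why: Acid hydrolysis of the ketal: the bridged isopropylidene ketal is strained by its forced non-chair shape and should hydrolyse under conditions that leave the secondary silyl ether and the benzoate intact.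

Step 9
Reactants: 14 (1S,2R,3R,6S)-1-(benzoyloxymethyl)-3-(tert-butyldimethylsilyloxy)cyclohex-4-ene-1,2,6-triol
Product: 15 (1R,2R,3R)-1-(benzoyloxymethyl)-3-(tert-butyldimethylsilyloxy)-1,2-dihydroxycyclohex-4-en-6-one
Conditions: MnO2 (activated, excess), CH2Cl2, 25 °C
Reagents that add atoms: none
Why: Allylic oxidation with MnO2: only the C6 carbinol is a free allylic alcohol (C3 is silylated, C2–OH is not allylic, C1–OH is tertiary), so the oxidant tells apart the two secondary hydroxyls freed in step 8 and stores C6 as the enone carbonyl.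

Step 10
Reactants: 15 (1R,2R,3R)-1-(benzoyloxymethyl)-3-(tert-butyldimethylsilyloxy)-1,2-dihydroxycyclohex-4-en-6-one
Product: 16 (1R,2R,3R)-2-acetoxy-1-(benzoyloxymethyl)-3-(tert-butyldimethylsilyloxy)-1-hydroxycyclohex-4-en-6-one
Conditions: Ac2O, pyridine, DMAP (cat.), CH2Cl2, 0 °C
Reagents that add atoms: acetic anhydride, CC(=O)OC(C)=O
Why: Acetylation: C2–OH is now the only secondary hydroxyl, and the tertiary α-ketol hydroxyl at C1 should be too hindered to be acylated under these conditions.

Step 11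
Reactants: 16 (1R,2R,3R)-2-acetoxy-1-(benzoyloxymethyl)-3-(tert-butyldimethylsilyloxy)-1-hydroxycyclohex-4-en-6-one
Product: 17 (1R,2R,3R)-2-acetoxy-1-(benzoyloxymethyl)-1,3-dihydroxycyclohex-4-en-6-one
Conditions: HF·pyridine, THF–pyridine, 0 °C
Reagents that add atoms: none
Why: Fluoride desilylation in a buffered acidic medium frees the C3 hydroxyl without generating the alkoxide that would let the cis C2 acetate migrate.

Step 12
Reactants: 17 (1R,2R,3R)-2-acetoxy-1-(benzoyloxymethyl)-1,3-dihydroxycyclohex-4-en-6-one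
Product: 19 (1R,2R,3S)-2,3-diacetoxy-1-(benzoyloxymethyl)-1-hydroxycyclohex-4-en-6-one, via alkoxyphosphonium acetate 18 (not isolated)
Conditions: PPh3, DIAD, AcOH, THF, 0 °C
Reagents that add atoms: acetic acid, CC(=O)O
Why: Mitsunobu reaction: only the secondary C3 hydroxyl can be activated (C1–OH is tertiary), and acetate displaces the phosphonium oxide in an SN2 step with inversion, entering anti to a pseudoaxial leaving group on the now flexible ring and without participation by the cis C2 acetate, which sets C3 (S) trans to C2.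

Step 13
Reactants: 19 (1R,2R,3S)-2,3-diacetoxy-1-(benzoyloxymethyl)-1-hydroxycyclohex-4-en-6-one
Product: 20 (1S,2R,3S,6S)-2,3-diacetoxy-1-(benzoyloxymethyl)cyclohex-4-ene-1,6-diol (EANPDB:ANNO_00166)
Conditions: NaBH4, CeCl3·7H2O, MeOH, −78 °C
Reagents that add atoms: none
Why: Luche reduction: CeCl3 steers the hydride to 1,2-addition, and in the half-chair that holds the C1 hydroxyl axial and the CH2OBz and both acetoxy groups equatorial the hydride should add axially, anti to the C1–O bond, so the new C6 hydroxyl is equatorial and cis to the C1 hydroxyl (6S); the esters survive the short, cold reaction.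

## Compound list

1 | 2,2-dimethyl-1,3-dioxan-5-one | CC1(C)OCC(=O)CO1 | starting material
2 | 3-(trimethylsilyl)prop-2-ynal | C[Si](C)(C)C#CC=O | starting material
3 | (4R)-4-[(1R)-1-hydroxy-3-(trimethylsilyl)prop-2-yn-1-yl]-2,2-dimethyl-1,3-dioxan-5-one | O=C1COC(C)(C)O[C@@H]1[C@H](O)C#C[Si](C)(C)C | intermediate
4 | (4R)-4-[(1R)-1-(tert-butyldimethylsilyloxy)-3-(trimethylsilyl)prop-2-yn-1-yl]-2,2-dimethyl-1,3-dioxan-5-one | O=C1COC(C)(C)O[C@@H]1[C@H](O[Si](C)(C)C(C)(C)C)C#C[Si](C)(C)C | intermediate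
5 | (4R)-4-[(1R)-1-(tert-butyldimethylsilyloxy)-3-iodoprop-2-yn-1-yl]-2,2-dimethyl-1,3-dioxan-5-one | O=C1COC(C)(C)O[C@@H]1[C@H](O[Si](C)(C)C(C)(C)C)C#CI | intermediate
6 | (4R)-4-[(1R,2Z)-1-(tert-butyldimethylsilyloxy)-3-iodoprop-2-en-1-yl]-2,2-dimethyl-1,3-dioxan-5-one | O=C1COC(C)(C)O[C@@H]1[C@H](O[Si](C)(C)C(C)(C)C)/C=C\I | intermediate
7 | potassium (4R)-4-[(1R,2Z)-1-(tert-butyldimethylsilyloxy)-3-iodoprop-2-en-1-yl]-2,2-dimethyl-4H-1,3-dioxin-5-olate | [K+].[O-]C1=COC(C)(C)O[C@@H]1[C@H](O[Si](C)(C)C(C)(C)C)/C=C\I | intermediate (not isolated)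
8 | (1R,5S,8R)-8-(tert-butyldimethylsilyloxy)-3,3-dimethyl-2,4-dioxabicyclo[3.3.1]non-6-en-9-one | O=C1[C@H]2OC(C)(C)O[C@@H]1[C@H](O[Si](C)(C)C(C)(C)C)C=C2 | intermediate
9 | trimethylsulfoxonium iodide | C[S+](C)(C)=O.[I-] | starting material
10 | (1R,5S,8R,9S)-8-(tert-butyldimethylsilyloxy)-9-[(dimethyloxosulfonio)methyl]-3,3-dimethyl-2,4-dioxabicyclo[3.3.1]non-6-en-9-olate | CC(C)(C)[Si](C)(C)O[C@@H]1C=C[C@@H]2OC(C)(C)O[C@H]1[C@]2([O-])C[S+](C)(C)=O | intermediate (not isolated)
11 | (1R,5S,8R,9S)-8-(tert-butyldimethylsilyloxy)-3,3-dimethylspiro[2,4-dioxabicyclo[3.3.1]non-6-ene-9,2'-oxirane] | CC(C)(C)[Si](C)(C)O[C@@H]1C=C[C@@H]2OC(C)(C)O[C@H]1[C@]23CO3 | intermediate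
12 | benzoic acid | OC(=O)c1ccccc1 | starting material
13 | [(1R,5S,8R,9S)-8-(tert-butyldimethylsilyloxy)-9-hydroxy-3,3-dimethyl-2,4-dioxabicyclo[3.3.1]non-6-en-9-yl]methyl benzoate | CC(C)(C)[Si](C)(C)O[C@@H]1C=C[C@@H]2OC(C)(C)O[C@H]1[C@]2(O)COC(=O)c3ccccc3 | intermediate
14 | (1S,2R,3R,6S)-1-(benzoyloxymethyl)-3-(tert-butyldimethylsilyloxy)cyclohex-4-ene-1,2,6-triol | CC(C)(C)[Si](C)(C)O[C@@H]1C=C[C@H](O)[C@@](O)(COC(=O)c2ccccc2)[C@@H]1O | intermediate
15 | (1R,2R,3R)-1-(benzoyloxymethyl)-3-(tert-butyldimethylsilyloxy)-1,2-dihydroxycyclohex-4-en-6-one | CC(C)(C)[Si](C)(C)O[C@@H]1C=CC(=O)[C@@](O)(COC(=O)c2ccccc2)[C@@H]1O | intermediate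
16 | (1R,2R,3R)-2-acetoxy-1-(benzoyloxymethyl)-3-(tert-butyldimethylsilyloxy)-1-hydroxycyclohex-4-en-6-one | CC(C)(C)[Si](C)(C)O[C@@H]1C=CC(=O)[C@@](O)(COC(=O)c2ccccc2)[C@@H]1OC(C)=O | intermediate
17 | (1R,2R,3R)-2-acetoxy-1-(benzoyloxymethyl)-1,3-dihydroxycyclohex-4-en-6-one | O[C@@H]1C=CC(=O)[C@@](O)(COC(=O)c2ccccc2)[C@@H]1OC(C)=O | intermediate
18 | {[(1R,5R,6R)-5-acetoxy-6-(benzoyloxymethyl)-6-hydroxy-4-oxocyclohex-2-en-1-yl]oxy}triphenylphosphonium acetate (the C3–O–PPh3 salt of 17) | c3ccccc3[P+](c4ccccc4)(c5ccccc5)O[C@@H]1C=CC(=O)[C@@](O)(COC(=O)c2ccccc2)[C@@H]1OC(C)=O.CC(=O)[O-] | intermediate (not isolated)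
19 | (1R,2R,3S)-2,3-diacetoxy-1-(benzoyloxymethyl)-1-hydroxycyclohex-4-en-6-one | CC(=O)O[C@H]1C=CC(=O)[C@@](O)(COC(=O)c2ccccc2)[C@@H]1OC(C)=O | intermediate
20 | (1S,2R,3S,6S)-2,3-diacetoxy-1-(benzoyloxymethyl)cyclohex-4-ene-1,6-diol | CC(=O)O[C@H]1C=C[C@H](O)[C@@](O)(COC(=O)c2ccccc2)[C@@H]1OC(C)=O | target

## Step count and risks

Total steps: 13. Longest linear sequence: 13 steps (1 and 2 to 20).

**Step 5 (bridging alkenylation).** Deprotonation at C2 in place of C6 may lead to β-elimination of the silyloxy group or to epimerisation. Reductive elimination may also be slow, because the ketal ring has to flatten as the bridge closes, so the vinylpalladium species is lost by protodeiodination. The fallback makes the same C5–C6 bond with the nucleophile fixed beforehand on the CH2 side and sets out from 4. Silver-catalysed protodesilylation of the alkyne (AgNO3 cat., acetone–H2O) would give (4R)-4-[(1R)-1-(tert-butyldimethylsilyloxy)prop-2-yn-1-yl]-2,2-dimethyl-1,3-dioxan-5-one F1. Kinetic enolisation at the unhindered C6 methylene and O-silylation (LiHMDS, TBSOTf, THF, −78 °C) would give the silyl enol ether tert-butyl{[(4R)-4-[(1R)-1-(tert-butyldimethylsilyloxy)prop-2-yn-1-yl]-2,2-dimethyl-4H-1,3-dioxin-5-yl]oxy}dimethylsilane F2. A cationic phosphine–gold catalyst, [(2-biphenylyl)(tBu)2P]Au(NCMe)SbF6, in wet CH2Cl2 would then effect the 6-endo-dig carbocyclisation of the enol ether onto the alkyne (Conia-ene type), a known entry to bicyclo[3.3.1]non-6-en-9-ones. This returns to the route at 8.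

**Step 6 (ylide epoxidation).** Facial selectivity may be poor if the ketal shields the carbonyl less than expected, so that the ylide also enters from the dioxane side, or addition to the hindered bridging ketone may be sluggish. The fallback delivers oxygen, not carbon, under hydroxyl direction and sets out from 8. Wittig methylenation (Ph3P=CH2, THF) would give (1S,5S,8R)-8-(tert-butyldimethylsilyloxy)-3,3-dimethyl-9-methylidene-2,4-dioxabicyclo[3.3.1]non-6-ene F3. Ketal hydrolysis (AcOH–H2O) would give (2S,3R,6S)-3-(tert-butyldimethylsilyloxy)-1-methylidenecyclohex-4-ene-2,6-diol F4. Epoxidation with VO(acac)2 (cat.) and tBuOOH should place the oxygen on the exocyclic alkene from the face of its two flanking cis hydroxyls, giving the (1S,2R,3R,6S)-1,7-epoxide of F4, 3-(tert-butyldimethylsilyloxy)-1,7-epoxy-1-methylcyclohex-4-ene-2,6-diol F5. Opening at C7 with benzoic acid and Ti(OiPr)4 returns to the route at 14.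

**Step 13 (Luche reduction).** Hydride addition syn to the C1–O bond would give the C6 epimer, and conjugate reduction may compete. The fallback never oxidises C6 and sets out from 14. Silylation of the less hindered allylic C6 hydroxyl (TBDPSCl, imidazole, DMF) would give (1R,2R,3R,6S)-1-(benzoyloxymethyl)-3-(tert-butyldimethylsilyloxy)-6-(tert-butyldiphenylsilyloxy)cyclohex-4-ene-1,2-diol F6. Acetylation (Ac2O, DMAP, pyridine) would give its 2-acetate, (1R,2R,3R,6S)-2-acetoxy-1-(benzoyloxymethyl)-3-(tert-butyldimethylsilyloxy)-6-(tert-butyldiphenylsilyloxy)cyclohex-4-en-1-ol F7. Selective removal of the tert-butyldimethylsilyl group (PPTS, MeOH, 40 °C) would give (1R,2R,3R,6S)-2-acetoxy-1-(benzoyloxymethyl)-6-(tert-butyldiphenylsilyloxy)cyclohex-4-ene-1,3-diol F8. Mitsunobu inversion (PPh3, DIAD, AcOH) would give (1R,2R,3S,6S)-2,3-diacetoxy-1-(benzoyloxymethyl)-6-(tert-butyldiphenylsilyloxy)cyclohex-4-en-1-ol F9. Desilylation with HF·pyridine returns to the route at 20.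

## Further compounds

F1 | step 5 | (4R)-4-[(1R)-1-(tert-butyldimethylsilyloxy)prop-2-yn-1-yl]-2,2-dimethyl-1,3-dioxan-5-one | O=C1COC(C)(C)O[C@@H]1[C@H](O[Si](C)(C)C(C)(C)C)C#C
F2 | step 5 | tert-butyl{[(4R)-4-[(1R)-1-(tert-butyldimethylsilyloxy)prop-2-yn-1-yl]-2,2-dimethyl-4H-1,3-dioxin-5-yl]oxy}dimethylsilane | CC(C)(C)[Si](C)(C)OC1=COC(C)(C)O[C@@H]1[C@H](O[Si](C)(C)C(C)(C)C)C#C
F3 | step 6 | (1S,5S,8R)-8-(tert-butyldimethylsilyloxy)-3,3-dimethyl-9-methylidene-2,4-dioxabicyclo[3.3.1]non-6-ene | CC(C)(C)[Si](C)(C)O[C@@H]1C=C[C@@H]2OC(C)(C)O[C@H]1C2=C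
F4 | step 6 | (2S,3R,6S)-3-(tert-butyldimethylsilyloxy)-1-methylidenecyclohex-4-ene-2,6-diol | CC(C)(C)[Si](C)(C)O[C@@H]1C=C[C@H](O)C(=C)[C@@H]1O
F5 | step 6 | (1S,2R,3R,6S)-3-(tert-butyldimethylsilyloxy)-1,7-epoxy-1-methylcyclohex-4-ene-2,6-diol (epoxide oxygen cis to the C2 and C6 hydroxyls) | CC(C)(C)[Si](C)(C)O[C@@H]1C=C[C@H](O)[C@@]2(CO2)[C@@H]1O
F6 | step 13 | (1R,2R,3R,6S)-1-(benzoyloxymethyl)-3-(tert-butyldimethylsilyloxy)-6-(tert-butyldiphenylsilyloxy)cyclohex-4-ene-1,2-diol | CC(C)(C)[Si](C)(C)O[C@@H]1C=C[C@H](O[Si](c2ccccc2)(c3ccccc3)C(C)(C)C)[C@@](O)(COC(=O)c4ccccc4)[C@@H]1O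
F7 | step 13 | (1R,2R,3R,6S)-2-acetoxy-1-(benzoyloxymethyl)-3-(tert-butyldimethylsilyloxy)-6-(tert-butyldiphenylsilyloxy)cyclohex-4-en-1-ol | CC(C)(C)[Si](C)(C)O[C@@H]1C=C[C@H](O[Si](c2ccccc2)(c3ccccc3)C(C)(C)C)[C@@](O)(COC(=O)c4ccccc4)[C@@H]1OC(C)=O
F8 | step 13 | (1R,2R,3R,6S)-2-acetoxy-1-(benzoyloxymethyl)-6-(tert-butyldiphenylsilyloxy)cyclohex-4-ene-1,3-diol | O[C@@H]1C=C[C@H](O[Si](c2ccccc2)(c3ccccc3)C(C)(C)C)[C@@](O)(COC(=O)c4ccccc4)[C@@H]1OC(C)=O
F9 | step 13 | (1R,2R,3S,6S)-2,3-diacetoxy-1-(benzoyloxymethyl)-6-(tert-butyldiphenylsilyloxy)cyclohex-4-en-1-ol | CC(=O)O[C@H]1C=C[C@H](O[Si](c2ccccc2)(c3ccccc3)C(C)(C)C)[C@@](O)(COC(=O)c4ccccc4)[C@@H]1OC(C)=O
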